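**Strategy.** The target is the epicatechin tetramer epicatechin-(4β→6)-epicatechin-(4β→8)-epicatechin-(4β→6)-epicatechin. Three units come from (−)-epicatechin; the top unit is built by disconnecting C2–C3 of its ring C. The precursor is an acyclic (Z)-enol acetate whose ring A oxygen O1 carries a 3,4-bis(benzyloxy)benzyl group. Hydride abstraction at that benzylic carbon gives an oxocarbenium ion, which the enol acetate attacks in a Prins closure. The step exploits the trioxygenated ring A, which stabilises a cation at C4: one operation forms C2–C3, closes ring C, sets the 2,3-cis pair and installs the C4 leaving group for the first interflavan bond. Bromine at C8 and orthogonal oxygen and sulfur leaving groups then steer the 4→6, 4→8 and 4→6 couplings.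

Key step: step 5

Remarks on the chemistry: flavan numbering is used (O1, C2, C3, C4, C4a, C5 to C8, C8a; ring B primed), and 4β means trans to the C3 oxygen. Compounds 1, 3 and 11 are taken as commercial. The sense of induction by the chiral phosphate in step 5 cannot be predicted with certainty; the (R)-acid is written, and its mirror image would be used if it favours the enantiomeric series.

Step 1
Reactants: 1 3,5-bis(benzyloxy)phenol
Product: 2 2,4-bis(benzyloxy)-6-hydroxybenzaldehyde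
Conditions: (CH2O)n, MgCl2, Et3N, MeCN, reflux
Reagents that add atoms: paraformaldehyde (as formaldehyde, C=O)
Why: Magnesium-mediated ortho-formylation (Casnati–Skattebøl) delivers the formyl group only ortho to the free phenol, and both ortho positions are equivalent, so a single salicylaldehyde should form.

Step 2
Reactants: 2 2,4-bis(benzyloxy)-6-hydroxybenzaldehyde; 3 3,4-bis(benzyloxy)benzyl chloride
Product: 4 2,4-bis(benzyloxy)-6-{[3,4-bis(benzyloxy)phenyl]methoxy}benzaldehyde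
Conditions: K2CO3, n-Bu4NI (cat.), DMF, 60 °C
Reagents that add atoms: none
Why: Williamson ether synthesis of the phenoxide with a reactive benzylic chloride installs the O1–CH2–aryl unit whose CH2 becomes C2.

Step 3
Reactants: 4 2,4-bis(benzyloxy)-6-{[3,4-bis(benzyloxy)phenyl]methoxy}benzaldehyde
Product: 5 1,5-bis(benzyloxy)-3-{[3,4-bis(benzyloxy)phenyl]methoxy}-2-ethynylbenzene
Conditions: Ohira–Bestmann reagent, K2CO3, MeOH/THF, 0 °C → rt
Reagents that add atoms: dimethyl (1-diazo-2-oxopropyl)phosphonate (COP(=O)(OC)C(=[N+]=[N-])C(C)=O)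
Why: Seyferth–Gilbert homologation in the Ohira–Bestmann variant converts the non-enolisable aryl aldehyde into the terminal alkyne under mild base that all ethers tolerate.

Step 4
Reactants: 5 1,5-bis(benzyloxy)-3-{[3,4-bis(benzyloxy)phenyl]methoxy}-2-ethynylbenzene
Product: 6 (Z)-2-[2,4-bis(benzyloxy)-6-{[3,4-bis(benzyloxy)phenyl]methoxy}phenyl]ethenyl acetate
Conditions: AcOH (1.5 equiv), [Ru(η3-CH2C(CH3)CH2)2(Ph2P(CH2)4PPh2)] (5 mol %), toluene, 60 °C
Reagents that add atoms: acetic acid (CC(=O)O)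
Why: Ruthenium-catalysed anti-Markovnikov addition of a carboxylic acid to a terminal alkyne proceeds through a ruthenium vinylidene and should give the (Z)-enol ester, the alkene geometry that later fixes C3.

Step 5
Reactants: 6 (Z)-2-[2,4-bis(benzyloxy)-6-{[3,4-bis(benzyloxy)phenyl]methoxy}phenyl]ethenyl acetate
Product: 9 3-O-acetyl-5,7,3',4'-tetra-O-benzyl-4β-(2-ethoxyethoxy)-(−)-epicatechin (2,3-cis and 3,4-trans), via aryl-oxocarbenium ion 7 (not isolated), via flavan-4-yl cation 8 (not isolated)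
Conditions: DDQ (2,3-dichloro-5,6-dicyano-1,4-benzoquinone, 1.1 equiv), (R)-3,3'-bis(2,4,6-triisopropylphenyl)-1,1'-binaphthyl-2,2'-diyl hydrogen phosphate (10 mol %), 2-ethoxyethanol (3 equiv), 4 Å MS, CH2Cl2, −40 → 0 °C
Reagents that add atoms: 2-ethoxyethanol (CCOCCO)
Why: Proposed new method: DDQ abstracts hydride from the one benzylic CH2 that bears a para-alkoxy donor (the future C2), and proton transfer from the chiral phosphoric acid to the reduced quinone leaves the aryl-oxocarbenium ion 7 paired with the chiral phosphate; the acetoxy-bearing alkene carbon (future C3) attacks C2, and the resulting C4 cation 8, stabilised by O1, O5 and O7 of ring A and bridged by the acetoxy group, is captured by 2-ethoxyethanol with return of the proton to the catalyst. The closest known reactions are the DDQ-mediated oxidative Prins cyclisation of benzylic ethers onto enol acetates and Prins cyclisations controlled by chiral Brønsted-acid counter-anions, but their combination on an aryl benzyl ether with a styrenyl enol ester has not been shown. Ring C is closed in a 6-endo-trig (Prins) mode through a chair-like transition state. At C2 and C3 the E-oxocarbenium geometry places ring B equatorial and the Z-enol geometry places the acetoxy group axial, which fixes the 2,3-cis relation, while the chiral anion chooses between the two mirror-image chairs and so sets the absolute configuration of (−)-epicatechin; at C4 the alcohol opens the acetoxonium bridge from the face anti to the acetoxy group (3,4-trans, 4β), a centre that is ionised again later. The step needs chemoselective hydride abstraction, secured by the 3,4-dialkoxybenzyl group (the four plain benzyl ethers are far less hydridic), and 6-endo instead of 5-exo attack, secured by ring A, which stabilises charge at C4 much better than the acyloxy group would at C3.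

Step 6
Reactants: 9 3-O-acetyl-5,7,3',4'-tetra-O-benzyl-4β-(2-ethoxyethoxy)-(−)-epicatechin
Product: 10 3-O-acetyl-5,7,3',4'-tetra-O-benzyl-8-bromo-4β-(2-ethoxyethoxy)-(−)-epicatechin
Conditions: N-bromosuccinimide (1.0 equiv), CH2Cl2, −78 → −20 °C
Reagents that add atoms: N-bromosuccinimide (O=C1CCC(=O)N1Br)
Why: Electrophilic aromatic bromination should occur at C8, the most nucleophilic position of the 5,7-dioxygenated ring A; the bromine stops this unit from acting as a nucleophile through C8 in the later couplings.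

Step 7
Reactants: 11 (−)-epicatechin
Product: 12 5,7,3',4'-tetra-O-benzyl-(−)-epicatechin
Conditions: BnBr (4.4 equiv), K2CO3, DMF, 0 °C → rt
Reagents that add atoms: benzyl bromide (BrCc1ccccc1)
Why: Williamson benzylation with a carbonate base alkylates the four phenols and leaves the far less acidic C3 alcohol free; C2 and C3 are taken unchanged from the chiral pool.

Step 8
Reactants: 12 5,7,3',4'-tetra-O-benzyl-(−)-epicatechin
Product: 13 5,7,3',4'-tetra-O-benzyl-8-bromo-(−)-epicatechin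
Conditions: N-bromosuccinimide (1.0 equiv), CH2Cl2, −78 °C → rt
Reagents that add atoms: N-bromosuccinimide (O=C1CCC(=O)N1Br)
Why: Electrophilic aromatic bromination of the benzylated flavan is selective for C8, which leaves C6 as the only nucleophilic ring A carbon.

Step 9
Reactants: 13 5,7,3',4'-tetra-O-benzyl-8-bromo-(−)-epicatechin
Product: 14 5,7,3',4'-tetra-O-benzyl-8-bromo-4β-(2-ethoxyethoxy)-(−)-epicatechin
Conditions: DDQ (2 equiv), 2-ethoxyethanol, CH2Cl2, rt
Reagents that add atoms: 2-ethoxyethanol (CCOCCO)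
Why: DDQ benzylic oxidation removes hydride from C4 to give the ring A-stabilised cation, which the alcohol captures anti to the C3 hydroxyl (4β).

Step 10
Reactants: 14 5,7,3',4'-tetra-O-benzyl-8-bromo-4β-(2-ethoxyethoxy)-(−)-epicatechin
Product: 15 5,7,3',4'-tetra-O-benzyl-8-bromo-4β-(phenylsulfanyl)-(−)-epicatechin
Conditions: PhSH (3 equiv), BF3·OEt2, CH2Cl2, −78 °C
Reagents that add atoms: thiophenol (Sc1ccccc1)
Why: Lewis-acid-mediated SN1 thiolysis exchanges the C4 ether for a thioether (attack anti to the C3 hydroxyl), a latent leaving group that hard Lewis acids do not ionise.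

Step 11
Reactants: 12 5,7,3',4'-tetra-O-benzyl-(−)-epicatechin
Product: 16 5,7,3',4'-tetra-O-benzyl-4β-(2-ethoxyethoxy)-(−)-epicatechin
Conditions: DDQ (2 equiv), 2-ethoxyethanol, CH2Cl2, rt
Reagents that add atoms: 2-ethoxyethanol (CCOCCO)
Why: The same DDQ benzylic oxidation at C4 with anti capture by the alcohol gives the 4β ether and leaves C8 free.

Step 12
Reactants: 10 3-O-acetyl-5,7,3',4'-tetra-O-benzyl-8-bromo-4β-(2-ethoxyethoxy)-(−)-epicatechin; 15 5,7,3',4'-tetra-O-benzyl-8-bromo-4β-(phenylsulfanyl)-(−)-epicatechin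
Product: 17 [3-O-acetyl-tetra-O-benzyl-8-bromoepicatechin]-(4β→6)-[tetra-O-benzyl-8-bromo-4β-(phenylsulfanyl)epicatechin]
Conditions: 15 (3 equiv), BF3·OEt2, 4 Å MS, CH2Cl2, −78 → −30 °C
Reagents that add atoms: none
Why: Friedel–Crafts-type interflavan coupling: BF3 ionises only the C4 ether of 10, the acetoxy-bridged cation is attacked anti to the C3 oxygen (4β), and C6 is the only free ring A carbon of 15 because C8 carries bromine, while the thioether stays intact.

Step 13
Reactants: 17 the (4β→6) dimer with the 4β-phenylsulfanyl group; 16 5,7,3',4'-tetra-O-benzyl-4β-(2-ethoxyethoxy)-(−)-epicatechin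
Product: 18 [3-O-acetyl-tetra-O-benzyl-8-bromoepicatechin]-(4β→6)-[tetra-O-benzyl-8-bromoepicatechin]-(4β→8)-[tetra-O-benzyl-4β-(2-ethoxyethoxy)epicatechin]
Conditions: 16 (2.5 equiv), AgOSO2CF3 (1.5 equiv), 2,6-di-tert-butyl-4-methylpyridine, 4 Å MS, CH2Cl2, −40 → 0 °C
Reagents that add atoms: none
Why: Thiophilic silver activation ionises the C4 thioether under buffered conditions that spare the ether of 16, and the cation is attacked anti to the C3 hydroxyl (4β) by C8, the more nucleophilic ring A position of 16 (Friedel–Crafts-type coupling).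

Step 14
Reactants: 18 the trimer with the 4β-(2-ethoxyethoxy) group; 13 5,7,3',4'-tetra-O-benzyl-8-bromo-(−)-epicatechin
Product: 19 [3-O-acetyl-tetra-O-benzyl-8-bromoepicatechin]-(4β→6)-[tetra-O-benzyl-8-bromoepicatechin]-(4β→8)-[tetra-O-benzylepicatechin]-(4β→6)-[tetra-O-benzyl-8-bromoepicatechin]
Conditions: 13 (4 equiv), BF3·OEt2, 4 Å MS, CH2Cl2, −78 → −30 °C
Reagents that add atoms: none
Why: Friedel–Crafts-type coupling: BF3 ionises the last C4 ether, and the cation is attacked anti to the C3 hydroxyl (4β) by C6 of 13, whose C8 is blocked by bromine.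

Step 15
Reactants: 19 the protected tetramer with one acetate
Product: 20 hexadeca-O-benzyl-tribromo tetramer with all four C3 hydroxyls free
Conditions: K2CO3 (cat.), MeOH/THF, rt
Reagents that add atoms: none
Why: Base-catalysed transesterification removes the single acetate without touching benzyl ethers, aryl bromides or the interflavan bonds.

Step 16
Reactants: 20 hexadeca-O-benzyl-tribromo tetramer
Product: 21 epicatechin-(4β→6)-epicatechin-(4β→8)-epicatechin-(4β→6)-epicatechin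
Conditions: H2 (1 atm), Pd(OH)2/C, Et3N (4 equiv), THF/MeOH/H2O, rt
Reagents that add atoms: none
Why: Catalytic hydrogenolysis cleaves the sixteen benzyl ethers and hydrodehalogenates the three aryl bromides under conditions that leave all stereocentres and the interflavan bonds untouched.

**Compound list**

1 | 3,5-bis(benzyloxy)phenol | Oc1cc(OCc2ccccc2)cc(OCc2ccccc2)c1 | starting material
2 | 2,4-bis(benzyloxy)-6-hydroxybenzaldehyde | O=Cc1c(O)cc(OCc2ccccc2)cc1OCc1ccccc1 | intermediate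
3 | 3,4-bis(benzyloxy)benzyl chloride | ClCc1ccc(OCc2ccccc2)c(OCc2ccccc2)c1 | starting material
4 | 2,4-bis(benzyloxy)-6-{[3,4-bis(benzyloxy)phenyl]methoxy}benzaldehyde | O=Cc1c(OCc2ccccc2)cc(OCc2ccccc2)cc1OCc1ccc(OCc2ccccc2)c(OCc2ccccc2)c1 | intermediate
5 | 1,5-bis(benzyloxy)-3-{[3,4-bis(benzyloxy)phenyl]methoxy}-2-ethynylbenzene | C#Cc1c(OCc2ccccc2)cc(OCc2ccccc2)cc1OCc1ccc(OCc2ccccc2)c(OCc2ccccc2)c1 | intermediate
6 | (Z)-2-[2,4-bis(benzyloxy)-6-{[3,4-bis(benzyloxy)phenyl]methoxy}phenyl]ethenyl acetate | CC(=O)O/C=C\c1c(OCc2ccccc2)cc(OCc2ccccc2)cc1OCc1ccc(OCc2ccccc2)c(OCc2ccccc2)c1 | intermediate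
7 | aryl-oxocarbenium ion formed from 6 by loss of hydride at the benzylic CH2 (future C2) | CC(=O)O/C=C\c1c(OCc2ccccc2)cc(OCc2ccccc2)cc1[O+]=Cc1ccc(OCc2ccccc2)c(OCc2ccccc2)c1 | intermediate
8 | (2R,3R)-3-O-acetyl-5,7,3',4'-tetra-O-benzylepicatechin-4-yl cation (2,3-cis) | c4ccccc4COc1cc(OCc4ccccc4)c2c(c1)O[C@H](c1ccc(OCc4ccccc4)c(OCc4ccccc4)c1)[C@H](OC(C)=O)[CH+]2 | intermediate
9 | 3-O-acetyl-5,7,3',4'-tetra-O-benzyl-4β-(2-ethoxyethoxy)-(−)-epicatechin | c4ccccc4COc1cc(OCc4ccccc4)c2c(c1)O[C@H](c1ccc(OCc4ccccc4)c(OCc4ccccc4)c1)[C@H](OC(C)=O)[C@H]2OCCOCC | intermediate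
10 | 3-O-acetyl-5,7,3',4'-tetra-O-benzyl-8-bromo-4β-(2-ethoxyethoxy)-(−)-epicatechin | c4ccccc4COc1cc(OCc4ccccc4)c2c(c1Br)O[C@H](c1ccc(OCc4ccccc4)c(OCc4ccccc4)c1)[C@H](OC(C)=O)[C@H]2OCCOCC | intermediate
11 | (−)-epicatechin, (2R,3R)-2-(3,4-dihydroxyphenyl)chromane-3,5,7-triol | Oc1cc(O)c2c(c1)O[C@H](c1ccc(O)c(O)c1)[C@H](O)C2 | starting material
12 | 5,7,3',4'-tetra-O-benzyl-(−)-epicatechin | c4ccccc4COc1cc(OCc4ccccc4)c2c(c1)O[C@H](c1ccc(OCc4ccccc4)c(OCc4ccccc4)c1)[C@H](O)C2 | intermediate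
13 | 5,7,3',4'-tetra-O-benzyl-8-bromo-(−)-epicatechin | c4ccccc4COc1cc(OCc4ccccc4)c2c(c1Br)O[C@H](c1ccc(OCc4ccccc4)c(OCc4ccccc4)c1)[C@H](O)C2 | intermediate
14 | 5,7,3',4'-tetra-O-benzyl-8-bromo-4β-(2-ethoxyethoxy)-(−)-epicatechin | c4ccccc4COc1cc(OCc4ccccc4)c2c(c1Br)O[C@H](c1ccc(OCc4ccccc4)c(OCc4ccccc4)c1)[C@H](O)[C@H]2OCCOCC | intermediate
15 | 5,7,3',4'-tetra-O-benzyl-8-bromo-4β-(phenylsulfanyl)-(−)-epicatechin | c4ccccc4COc1cc(OCc4ccccc4)c2c(c1Br)O[C@H](c1ccc(OCc4ccccc4)c(OCc4ccccc4)c1)[C@H](O)[C@H]2Sc1ccccc1 | intermediate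
16 | 5,7,3',4'-tetra-O-benzyl-4β-(2-ethoxyethoxy)-(−)-epicatechin | c4ccccc4COc1cc(OCc4ccccc4)c2c(c1)O[C@H](c1ccc(OCc4ccccc4)c(OCc4ccccc4)c1)[C@H](O)[C@H]2OCCOCC | intermediate
17 | [3-O-acetyl-tetra-O-benzyl-8-bromoepicatechin]-(4β→6)-[tetra-O-benzyl-8-bromo-4β-(phenylsulfanyl)epicatechin] | c4ccccc4COc1cc(OCc4ccccc4)c2c(c1Br)O[C@H](c1ccc(OCc4ccccc4)c(OCc4ccccc4)c1)[C@H](OC(C)=O)[C@H]2c1c(OCc4ccccc4)c(Br)c2c(c1OCc4ccccc4)[C@H](Sc1ccccc1)[C@@H](O)[C@@H](c1ccc(OCc4ccccc4)c(OCc4ccccc4)c1)O2 | intermediate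
18 | [3-O-acetyl-tetra-O-benzyl-8-bromoepicatechin]-(4β→6)-[tetra-O-benzyl-8-bromoepicatechin]-(4β→8)-[tetra-O-benzyl-4β-(2-ethoxyethoxy)epicatechin] | c4ccccc4COc1cc(OCc4ccccc4)c2c(c1Br)O[C@H](c1ccc(OCc4ccccc4)c(OCc4ccccc4)c1)[C@H](OC(C)=O)[C@H]2c1c(OCc4ccccc4)c(Br)c2c(c1OCc4ccccc4)[C@H](c1c(OCc4ccccc4)cc(OCc4ccccc4)c3c1O[C@H](c1ccc(OCc4ccccc4)c(OCc4ccccc4)c1)[C@H](O)[C@H]3OCCOCC)[C@@H](O)[C@@H](c1ccc(OCc4ccccc4)c(OCc4ccccc4)c1)O2 | intermediate
19 | [3-O-acetyl-tetra-O-benzyl-8-bromoepicatechin]-(4β→6)-[tetra-O-benzyl-8-bromoepicatechin]-(4β→8)-[tetra-O-benzylepicatechin]-(4β→6)-[tetra-O-benzyl-8-bromoepicatechin] | c4ccccc4COc1cc(OCc4ccccc4)c2c(c1Br)O[C@H](c1ccc(OCc4ccccc4)c(OCc4ccccc4)c1)[C@H](OC(C)=O)[C@H]2c1c(OCc4ccccc4)c(Br)c2c(c1OCc4ccccc4)[C@H](c1c(OCc4ccccc4)cc(OCc4ccccc4)c3c1O[C@H](c1ccc(OCc4ccccc4)c(OCc4ccccc4)c1)[C@H](O)[C@H]3c1c(OCc4ccccc4)c(Br)c3c(c1OCc4ccccc4)C[C@@H](O)[C@@H](c1ccc(OCc4ccccc4)c(OCc4ccccc4)c1)O3)[C@@H](O)[C@@H](c1ccc(OCc4ccccc4)c(OCc4ccccc4)c1)O2 | intermediate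
20 | the same tetramer with the top-unit C3 hydroxyl free (sixteen benzyl ethers, bromine at C8 of units 1, 2 and 4) | c4ccccc4COc1cc(OCc4ccccc4)c2c(c1Br)O[C@H](c1ccc(OCc4ccccc4)c(OCc4ccccc4)c1)[C@H](O)[C@H]2c1c(OCc4ccccc4)c(Br)c2c(c1OCc4ccccc4)[C@H](c1c(OCc4ccccc4)cc(OCc4ccccc4)c3c1O[C@H](c1ccc(OCc4ccccc4)c(OCc4ccccc4)c1)[C@H](O)[C@H]3c1c(OCc4ccccc4)c(Br)c3c(c1OCc4ccccc4)C[C@@H](O)[C@@H](c1ccc(OCc4ccccc4)c(OCc4ccccc4)c1)O3)[C@@H](O)[C@@H](c1ccc(OCc4ccccc4)c(OCc4ccccc4)c1)O2 | intermediate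
21 | epicatechin-(4β→6)-epicatechin-(4β→8)-epicatechin-(4β→6)-epicatechin (CNP0120618.1) | Oc1cc(O)c2c(c1)O[C@H](c1ccc(O)c(O)c1)[C@H](O)[C@H]2c1c(O)cc2c(c1O)[C@H](c1c(O)cc(O)c3c1O[C@H](c1ccc(O)c(O)c1)[C@H](O)[C@H]3c1c(O)cc3c(c1O)C[C@@H](O)[C@@H](c1ccc(O)c(O)c1)O3)[C@@H](O)[C@@H](c1ccc(O)c(O)c1)O2 | target

**Step count and risks**

Total steps: 16. Longest linear sequence: 11 steps (steps 1 to 6, then 12 to 16).

Step 5. The chiral phosphate may fail to discriminate the two mirror-image chair transition states, so that the cyclisation gives little or no enantiomeric excess. The fallback sets out from 6. The cyclisation is run as the known racemic DDQ oxidative Prins reaction (DDQ, 2,6-dichloropyridine, LiClO4, 2-ethoxyethanol, 4 Å MS, ClCH2CH2Cl), which should give 9 together with its mirror image, the enantiomer of 9 F1. Bromination as in step 6 then gives 10 together with the enantiomer of 10 F2. Coupling of this racemate with enantiopure 15 as in step 12 gives 17 and the diastereomeric dimer with the mirror-image top unit F3; the two differ at all three centres of the top unit and are separated by chromatography. The route is rejoined at 17.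

Step 4. The hindered, electron-rich alkyne may form the ruthenium vinylidene slowly, so that Markovnikov addition or loss of Z geometry competes.

Step 14. Friedel–Crafts attack by the bromine-deactivated C6 of 13 on the hindered trimer cation may be slow, so that self-condensation through the free C6 of the third unit or acid cleavage of the existing interflavan bonds takes over. The fallback sets out from 16 and forms the 4→6 bond on monomers. Iodination of 16 with N-iodosuccinimide caps C8 and gives 5,7,3',4'-tetra-O-benzyl-4β-(2-ethoxyethoxy)-8-iodoepicatechin F4. Coupling with 13 (BF3·OEt2, CH2Cl2, −78 °C) gives the (4β→6) dimer carrying iodine on the upper and bromine on the lower unit F5. Iodine–magnesium exchange with (CH3)2CHMgCl·LiCl at −20 °C, which leaves the aryl bromide alone, followed by methanol gives the (4β→6) dimer with free C8 on its upper unit F6. F6 is then joined to 17 under the silver conditions of step 13, and the route is rejoined at 19.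

**Further compounds**

F1 | step 5 | enantiomer of 9 | c4ccccc4COc1cc(OCc4ccccc4)c2c(c1)O[C@@H](c1ccc(OCc4ccccc4)c(OCc4ccccc4)c1)[C@@H](OC(C)=O)[C@@H]2OCCOCC
F2 | step 5 | enantiomer of 10 | c4ccccc4COc1cc(OCc4ccccc4)c2c(c1Br)O[C@@H](c1ccc(OCc4ccccc4)c(OCc4ccccc4)c1)[C@@H](OC(C)=O)[C@@H]2OCCOCC
F3 | step 5 | diastereomer of 17 with the mirror-image top unit | c4ccccc4COc1cc(OCc4ccccc4)c2c(c1Br)O[C@@H](c1ccc(OCc4ccccc4)c(OCc4ccccc4)c1)[C@@H](OC(C)=O)[C@@H]2c1c(OCc4ccccc4)c(Br)c2c(c1OCc4ccccc4)[C@H](Sc1ccccc1)[C@@H](O)[C@@H](c1ccc(OCc4ccccc4)c(OCc4ccccc4)c1)O2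
F4 | step 14 | 5,7,3',4'-tetra-O-benzyl-4β-(2-ethoxyethoxy)-8-iodo-(−)-epicatechin | c4ccccc4COc1cc(OCc4ccccc4)c2c(c1I)O[C@H](c1ccc(OCc4ccccc4)c(OCc4ccccc4)c1)[C@H](O)[C@H]2OCCOCC
F5 | step 14 | [tetra-O-benzyl-8-iodoepicatechin]-(4β→6)-[tetra-O-benzyl-8-bromoepicatechin] | c4ccccc4COc1cc(OCc4ccccc4)c2c(c1I)O[C@H](c1ccc(OCc4ccccc4)c(OCc4ccccc4)c1)[C@H](O)[C@H]2c1c(OCc4ccccc4)c(Br)c2c(c1OCc4ccccc4)C[C@@H](O)[C@@H](c1ccc(OCc4ccccc4)c(OCc4ccccc4)c1)O2
F6 | step 14 | [tetra-O-benzylepicatechin]-(4β→6)-[tetra-O-benzyl-8-bromoepicatechin] | c4ccccc4COc1cc(OCc4ccccc4)c2c(c1)O[C@H](c1ccc(OCc4ccccc4)c(OCc4ccccc4)c1)[C@H](O)[C@H]2c1c(OCc4ccccc4)c(Br)c2c(c1OCc4ccccc4)C[C@@H](O)[C@@H](c1ccc(OCc4ccccc4)c(OCc4ccccc4)c1)O2
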